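All runs were computed from invented constants; noise was put on by code.

Percent of the substrate charged is the unit to read this flask in: substrate and product should sum to 100, and any shortfall is material held out of sight. The new flask carries a catalyst charge between those of two earlier runs.

common to all: substrate 0.80 M
- red: free catalyst 80 mM; run made earlier
- grey: free catalyst 180 mM; run made earlier
- flask: free catalyst 120 mM; time 2.0 h

- red (time / min: substrate / %, product / %): 15.0: 21.9, 75.5; 40.0: 4.9, 93.8; 80.0: 4.7, 93.2; 120: 4.1, 95.2
- grey (time / min: substrate / %, product / %): 15.0: 6.0, 90.8; 40.0: 3.8, 93.2; 80.0: 3.6, 93.6; 120: 4.3, 92.6

(each reading ± 0.5 percentage points)

* at 2.0 h, what has stopped the reaction, if anything has (no working catalyst is left / all of the substrate has reacted / it is still moving / forward and back rates have come level)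
* part of the substrate gone at 2.0 h
* the product standing at 2.0 h, as a percentage of the substrate charged
* the catalyst intermediate B standing at 2.0 h, as a percentage of the substrate charged

- the reaction counts as stopped when no species that holds the substrate changes by six tenths of a point or more over the second half of the time

I build the flask up one process at a time. Take first the main step alone, substrate to product, as pseudo-first-order. Substrate in the red run fell to 21.9% in 15.0 min, a half-life of 6.85 min. Scaled by catalyst, the flask gets 4.56 min, far shorter than 2.0 h, so this step by itself has 26.3 half-lives to run.

Now add the way back. From 40.0 min on, the readings of both runs level off, and their mean ratios of product to substrate are 20.6 for red and 23.9 for grey, pooled 22.1. Call this reading the plateau ratio, c(product) over c(substrate) once the readings level off. Its closeness across 2.25 times the catalyst points to forward and back rates having come level, and with nothing held it puts substrate at 4.33%.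

Last, add the holding. The mean shortfall is 1.37% in red and 2.97% in grey, on average 13.4% of the catalyst charged. For the flask I reckon 2.01% of the substrate charged to be held, which I assign to catalyst intermediate B, and the plateau ratio divides the remainder: substrate 4.24%, product 93.7%.

The forecast stands close to this: forward and back rates have come level, conversion 95.7%, product 93.7%, catalyst intermediate B 2%, on the grounds that “this is equilibrium rather than catalyst death”.

At 2.0 h the flask gives: forward and back rates have come level, with conversion 96.1%, product 93.6% and catalyst intermediate B 1.59%.

substrate + free catalyst ⇌ catalyst intermediate A (K = 2.20 /M, k = 0.0378 /M/s); catalyst intermediate A ⇌ catalyst intermediate B (K = 1.83, k = 0.347 /s); catalyst intermediate B ⇌ free catalyst + product (K = 5.92 M, k = 0.0643 /s) The flask's ratio of product to substrate is 23.8 against the plateau ratio 22.1 read from the runs, and catalyst intermediate A stands in the flask at a further 0.867% of the substrate charged. The neighbouring flask, charged with 0.48 M of free catalyst, holds 9.24% in the two intermediates, so the plateau ratio gives it 3.93% substrate. That flask stands at product 87.1% and substrate 3.7%.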